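**Retrosynthetic overview**

1. Numbering and feature: hydroazulene numbering is used (five-membered ring C1–C2–C3–C3a–C8a, seven-membered ring C3a–C4–C5–C6–C7–C8–C8a; β is the face of the C8a methyl, α the opposite face). The strategy rests on the five-membered ring, where the C3a hydroxyl is 1,3 to the central carbon of the C3 isopropyl group and isopropyl, OH and methyl on C3, C3a and C8a are all β. With that carbon as a carbonyl, C3–C3a is the bond of a β-hydroxy ketone (a latent aldol).
2. Target ⇒ anti opening at C7 of the 6α,7α-epoxide by p-anisate; epoxide ⇒ C6–C7 olefin; isopropyl ⇒ acetyl (methylenation, hydrogenation).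
3. Key disconnection C3–C3a: copper hydride reductive aldol of keto-enone 11. The five-membered ring is closed last, onto the finished seven-membered ring, and C8a relays its configuration to C3a and C3.
4. 11 ⇒ cross-metathesis of allyl ketone 9 with methyl vinyl ketone; 9 ⇒ Pd/PHOX allylation of the tetrasubstituted silyl enol ether of 2,5-dimethylcyclohept-4-enone (sets C8a).
5. The seven-membered ring is formed first, by Claisen ring expansion of a 2-ethylidene-5-vinyltetrahydrofuran made from ethyl levulinate and vinylmagnesium bromide.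

Key step: step 7

**Remarks on the chemistry (assumptions)**

- The sense of induction of (S)-t-Bu-PHOX in step 5 is assumed to be the one established for 2-methylcycloalkanone enolates, which corresponds to R at the quaternary carbon here (the ring allylic CH2 outranks the allyl group). If the opposite sense were found, the (R)-ligand would be used.
- The allyl enol carbonate is replaced by the thermodynamic silyl enol ether (steps 4 and 5), because the allylation must start from the more substituted enolate and direct carbonate formation would not secure that regiochemistry.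
- Compounds 3 to 6 are racemic and 7 is achiral; absolute configuration enters only at step 5.

**Route**

Step 1
Reactants: 1 ethyl levulinate; 2 vinylmagnesium bromide
Product: 4 rac-5-methyl-5-vinyldihydrofuran-2(3H)-one, via bromomagnesium alkoxide 3 (not isolated)
Conditions: 2 (1.05 equiv), THF, −78 → 25 °C; aq. NH4Cl
Reagents that add atoms: none
Why: Grignard addition to the ketone, which is far more electrophilic than the ester at low temperature, gives tertiary alkoxide 3, which lactonises onto the ester on warming; the racemic centre is erased in step 3.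

Step 2
Reactants: 4 rac-5-methyl-5-vinyldihydrofuran-2(3H)-one
Product: 5 rac-(Z)-2-ethylidene-5-methyl-5-vinyltetrahydrofuran
Conditions: CH3CHBr2, TiCl4, TMEDA, Zn, PbCl2 (cat.), THF, 0 → 25 °C; aq. K2CO3, filtration through Et3N-deactivated basic alumina
Reagents that add atoms: 1,1-dibromoethane, CC(Br)Br
Why: Takai–Utimoto alkylidenation of the lactone carbonyl with the non-basic zinc/low-valent titanium ethylidene reagent should give the exocyclic enol ether without enolisation or attack on the vinyl group; the olefin geometry is of no consequence.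

Step 3
Reactants: 5 rac-(Z)-2-ethylidene-5-methyl-5-vinyltetrahydrofuran
Product: 6 rac-2,5-dimethylcyclohept-4-en-1-one
Conditions: toluene, Et3N (trace), sealed tube, 180 °C
Reagents that add atoms: none
Why: Claisen rearrangement of the allyl vinyl ether embedded in 5 (C–C bond between the ethylidene carbon and the vinyl terminus, C5–O cleavage) expands the five-membered ring to the cyclohept-4-enone with a cis ring olefin, the known ring expansion of 2-alkylidene-5-vinyltetrahydrofurans; the C2 centre is racemic and is erased in step 4.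

Step 4
Reactants: 6 rac-2,5-dimethylcyclohept-4-en-1-one
Product: 7 [(2,5-dimethylcyclohepta-1,4-dien-1-yl)oxy]trimethylsilane
Conditions: TMSCl, NaI, Et3N, MeCN, 25 → 50 °C
Reagents that add atoms: chlorotrimethylsilane, C[Si](C)(C)Cl
Why: Equilibrating silylation with iodotrimethylsilane formed in the flask should favour the thermodynamic, tetrasubstituted silyl enol ether toward the methyl-bearing α-carbon, which fixes the site of allylation; any product from the minor isomer is separable after step 5.

Step 5
Reactants: 7 [(2,5-dimethylcyclohepta-1,4-dien-1-yl)oxy]trimethylsilane; 8 diallyl carbonate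
Product: 9 (R)-2-allyl-2,5-dimethylcyclohept-4-en-1-one
Conditions: Pd2(dba)3 (2.5 mol%), (S)-t-Bu-PHOX (6.25 mol%), 8 (1.05 equiv), Bu4N[Ph3SiF2] (35 mol%), THF, 25 °C
Reagents that add atoms: none
Why: Enantioselective Tsuji allylation of a silyl enol ether, in which fluoride releases the enolate, zerovalent palladium and 8 give the π-allyl complex, and C–C bond formation in the PHOX-bound allyl palladium enolate sets the quaternary C8a centre under ligand control with retention of enolate regiochemistry.

Step 6
Reactants: 9 (R)-2-allyl-2,5-dimethylcyclohept-4-en-1-one; 10 methyl vinyl ketone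
Product: 11 (R)-2,5-dimethyl-2-[(E)-4-oxopent-2-en-1-yl]cyclohept-4-en-1-one
Conditions: second-generation Grubbs catalyst (H2IMes)(PCy3)Cl2Ru=CHPh (5 mol%), 10 (4 equiv), CH2Cl2, 40 °C
Reagents that add atoms: none
Why: Olefin cross-metathesis of the terminal allyl olefin with the electron-poor enone partner should give the E enone, the trisubstituted ring olefin being too hindered to engage the ruthenium carbene.

Step 7
Reactants: 11 (R)-2,5-dimethyl-2-[(E)-4-oxopent-2-en-1-yl]cyclohept-4-en-1-one
Product: 14 1-[(3S,3aS,8aR)-3a-hydroxy-6,8a-dimethyl-1,2,3,3a,4,5,8,8a-octahydroazulen-3-yl]ethan-1-one, via copper enolate 12 (not isolated), via copper aldolate 13 (not isolated)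
Conditions: [(Ph3P)CuH]6 (0.25 equiv, 1.5 equiv of hydride), degassed toluene, −40 → −10 °C; aq. NH4Cl
Reagents that add atoms: none
Why: The phosphine-bound copper hydride delivers hydride to C2 of the s-cis enone and leaves the Z copper enolate 12, whose C3 adds to the C3a ketone to give aldolate 13 and, on protonation, 14; the closest known reaction type is the copper hydride reductive aldol cyclisation of keto-enones. The five-membered ring closes in a 5-(enolexo)-exo-trig mode. C3a is set by the tether: C1 hangs from C8a, so C3 can reach only the carbonyl face syn to C1, and a trans closure would need a torsion about C8a–C3a that the cycloheptenone cannot adopt; the new oxygen therefore ends cis to the angular methyl. C3 is set by the copper bridge between enolate oxygen and ketone oxygen in a closed chair-like transition state, which places the acetyl group cis to the new alkoxide. The step needs chemoselectivity (1,4-reduction ahead of 1,2-reduction, isolated C6–C7 olefin untouched), secured by the soft hydride at low temperature, and diastereoselectivity at C3a and C3, secured by the short tether and the chelate, while the quaternary C8a cannot epimerise.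

Step 8
Reactants: 14 1-[(3S,3aS,8aR)-3a-hydroxy-6,8a-dimethyl-1,2,3,3a,4,5,8,8a-octahydroazulen-3-yl]ethan-1-one
Product: 15 (3R,3aS,8aR)-6,8a-dimethyl-3-(prop-1-en-2-yl)-2,3,4,5,8,8a-hexahydroazulen-3a(1H)-ol
Conditions: Zn, CH2Br2, TiCl4 (preformed reagent, excess), THF/CH2Cl2, 0 → 25 °C
Reagents that add atoms: dibromomethane, BrCBr
Why: Takai–Lombardo methylenation with the non-basic zinc/titanium methylene reagent should convert the hindered methyl ketone into the isopropenyl group without retro-aldol cleavage or epimerisation at C3, and it tolerates the free tertiary hydroxyl.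

Step 9
Reactants: 15 (3R,3aS,8aR)-6,8a-dimethyl-3-(prop-1-en-2-yl)-2,3,4,5,8,8a-hexahydroazulen-3a(1H)-ol
Product: 16 (3R,3aS,8aR)-6,8a-dimethyl-3-(propan-2-yl)-2,3,4,5,8,8a-hexahydroazulen-3a(1H)-ol
Conditions: H2 (1 atm), RhCl(PPh3)3 (10 mol%), toluene/EtOH, 25 °C
Reagents that add atoms: none
Why: Homogeneous hydrogenation with RhCl(PPh3)3 reduces the 1,1-disubstituted olefin much faster than the trisubstituted ring olefin, and no stereocentre is created.

Step 10
Reactants: 16 (3R,3aS,8aR)-6,8a-dimethyl-3-(propan-2-yl)-2,3,4,5,8,8a-hexahydroazulen-3a(1H)-ol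
Product: 17 triethyl{[(3R,3aS,8aR)-6,8a-dimethyl-3-(propan-2-yl)-2,3,4,5,8,8a-hexahydroazulen-3a(1H)-yl]oxy}silane
Conditions: TESOTf, 2,6-lutidine, CH2Cl2, −78 → 0 °C
Reagents that add atoms: triethylsilyl trifluoromethanesulfonate, CC[Si](CC)(CC)OS(=O)(=O)C(F)(F)F
Why: Silyl triflate silylation of the hindered tertiary alcohol gives an ether that blocks transannular attack of O3a on C6 of the later epoxide and removes hydrogen-bond delivery of the peracid to the β-face.

Step 11
Reactants: 17 triethyl{[(3R,3aS,8aR)-6,8a-dimethyl-3-(propan-2-yl)-2,3,4,5,8,8a-hexahydroazulen-3a(1H)-yl]oxy}silane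
Product: 18 (6R,7S)-6,7-epoxide of 17 (epoxide oxygen on the α-face; other centres 3R,3aS,8aR)
Conditions: mCPBA, NaHCO3 (solid buffer), CH2Cl2, 0 °C
Reagents that add atoms: 3-chloroperbenzoic acid, OOC(=O)c1cccc(Cl)c1
Why: Prilezhaev epoxidation of the trisubstituted olefin, expected from the α-face because the β-face of the seven-membered ring carries the angular methyl (1,3 to C7) and the triethylsilyloxy group, which sets C6 (oxygen α, methyl β) and C7 (oxygen α).

Step 12
Reactants: 18 (6R,7S)-6,7-epoxide of 17; 19 p-anisic acid
Product: 20 (3R,3aS,6R,7R,8aR)-6-hydroxy-6,8a-dimethyl-3-(propan-2-yl)-3a-(triethylsilyloxy)decahydroazulen-7-yl 4-methoxybenzoate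
Conditions: 19 (3 equiv), Cs2CO3 (1 equiv), DMF, 100 °C
Reagents that add atoms: none
Why: SN2 opening of the epoxide by caesium carboxylate at the secondary C7 (the tertiary C6 is closed to backside attack) proceeds with inversion, so the anisate arrives on the β-face while the C6–O bond stays α, and the excess free acid protonates the tertiary alkoxide so that the epoxide does not re-form.

Step 13
Reactants: 20 (3R,3aS,6R,7R,8aR)-6-hydroxy-6,8a-dimethyl-3-(propan-2-yl)-3a-(triethylsilyloxy)decahydroazulen-7-yl 4-methoxybenzoate
Product: 21 (3R,3aS,6R,7R,8aR)-3a,6-dihydroxy-6,8a-dimethyl-3-(propan-2-yl)decahydroazulen-7-yl 4-methoxybenzoate (target)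
Conditions: HF·pyridine, pyridine, THF, 0 → 25 °C
Reagents that add atoms: none
Why: Fluoride-driven cleavage of the Si–O bond under pyridine-buffered conditions should free the C3a hydroxyl without acyl migration, ester cleavage or ionisation of the tertiary alcohols.

**Compound list**

1 | ethyl levulinate (ethyl 4-oxopentanoate) | CCOC(=O)CCC(C)=O | starting material
2 | vinylmagnesium bromide | C=C[Mg]Br | starting material
3 | bromomagnesium alkoxide of rac-ethyl 4-hydroxy-4-methylhex-5-enoate | CCOC(=O)CCC(C)(C=C)O[Mg]Br | intermediate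
4 | rac-5-methyl-5-vinyldihydrofuran-2(3H)-one | CC1(C=C)CCC(=O)O1 | intermediate
5 | rac-(Z)-2-ethylidene-5-methyl-5-vinyltetrahydrofuran | C/C=C1/CCC(C)(C=C)O1 | intermediate
6 | rac-2,5-dimethylcyclohept-4-en-1-one | CC1CC=C(C)CCC1=O | intermediate
7 | [(2,5-dimethylcyclohepta-1,4-dien-1-yl)oxy]trimethylsilane | C[Si](C)(C)OC1=C(C)CC=C(C)CC1 | intermediate
8 | diallyl carbonate | C=CCOC(=O)OCC=C | starting material
9 | (R)-2-allyl-2,5-dimethylcyclohept-4-en-1-one | CC1=CC[C@@](C)(CC=C)C(=O)CC1 | intermediate
10 | methyl vinyl ketone (but-3-en-2-one) | CC(=O)C=C | starting material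
11 | (R)-2,5-dimethyl-2-[(E)-4-oxopent-2-en-1-yl]cyclohept-4-en-1-one | CC1=CC[C@@](C)(C/C=C/C(C)=O)C(=O)CC1 | intermediate
12 | copper Z-enolate of (R)-2,5-dimethyl-2-(4-oxopentyl)cyclohept-4-en-1-one (Ph3P on copper omitted) | CC1=CC[C@@](C)(CC/C=C(/C)O[Cu])C(=O)CC1 | intermediate
13 | copper aldolate of 14 (Ph3P on copper omitted) | CC1=CC[C@@]2(C)CC[C@H](C(C)=O)[C@@]2(O[Cu])CC1 | intermediate
14 | 1-[(3S,3aS,8aR)-3a-hydroxy-6,8a-dimethyl-1,2,3,3a,4,5,8,8a-octahydroazulen-3-yl]ethan-1-one (acetyl, OH and angular methyl all β, cis-fused) | CC1=CC[C@@]2(C)CC[C@H](C(C)=O)[C@@]2(O)CC1 | intermediate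
15 | (3R,3aS,8aR)-6,8a-dimethyl-3-(prop-1-en-2-yl)-2,3,4,5,8,8a-hexahydroazulen-3a(1H)-ol | CC1=CC[C@@]2(C)CC[C@H](C(C)=C)[C@@]2(O)CC1 | intermediate
16 | (3R,3aS,8aR)-6,8a-dimethyl-3-(propan-2-yl)-2,3,4,5,8,8a-hexahydroazulen-3a(1H)-ol | CC1=CC[C@@]2(C)CC[C@H](C(C)C)[C@@]2(O)CC1 | intermediate
17 | triethylsilyl ether of 16 at O3a | CC1=CC[C@@]2(C)CC[C@H](C(C)C)[C@@]2(O[Si](CC)(CC)CC)CC1 | intermediate
18 | (3R,3aS,6R,7S,8aR)-6,7-epoxide of 17, epoxide oxygen α | C[C@]12O[C@H]1C[C@@]3(C)CC[C@H](C(C)C)[C@@]3(O[Si](CC)(CC)CC)CC2 | intermediate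
19 | p-anisic acid (4-methoxybenzoic acid) | COc1ccc(C(=O)O)cc1 | starting material
20 | (3R,3aS,6R,7R,8aR)-6-hydroxy-6,8a-dimethyl-3-(propan-2-yl)-3a-(triethylsilyloxy)decahydroazulen-7-yl 4-methoxybenzoate | COc1ccc(C(=O)O[C@@H]2C[C@@]3(C)CC[C@H](C(C)C)[C@@]3(O[Si](CC)(CC)CC)CC[C@@]2(C)O)cc1 | intermediate
21 | (3R,3aS,6R,7R,8aR)-3a,6-dihydroxy-6,8a-dimethyl-3-(propan-2-yl)decahydroazulen-7-yl 4-methoxybenzoate (CNP0244624.1) | COc1ccc(C(=O)O[C@@H]2C[C@@]3(C)CC[C@H](C(C)C)[C@@]3(O)CC[C@@]2(C)O)cc1 | target

**Step count**

Total: 13 steps. Longest linear sequence: 13 steps, from ethyl levulinate.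

**Steps most likely to fail**

Step 12. The carboxylate is a weak nucleophile and must approach C7 from the β-face past the angular methyl. The substitution may therefore be slow enough for acid-promoted ionisation at the tertiary C6, or loss of the silyl group followed by transannular attack of O3a on C6, to compete. The fallback sets out from 18 and uses hydroxide, a small, strong and irreversible nucleophile (KOH, DMSO/H2O, 100 °C). Anti opening at C7 should give (3R,3aS,6R,7R,8aR)-6,8a-dimethyl-3-(propan-2-yl)-3a-(triethylsilyloxy)decahydroazulene-6,7-diol F1. Its only secondary hydroxyl is then esterified with 19 (EDC·HCl, DMAP, CH2Cl2), the two tertiary oxygens being unreactive. The route is rejoined at 20.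

Step 11. Facial selectivity may be poor or reversed if the seven-membered ring reacts through a conformer in which C1 of the five-membered ring screens the α-face, so that the peracid approaches from the β-face. The fallback sets out from 17 and exploits that same preference. NBS in THF/H2O at 0 °C should place the bromonium ion on the β-face, and water then opens it at the tertiary C6 from the α-face to give the bromohydrin (3R,3aS,6R,7R,8aR)-7-bromo-6,8a-dimethyl-3-(propan-2-yl)-3a-(triethylsilyloxy)decahydroazulen-6-ol F2. K2CO3 in MeOH closes the 6α-alkoxide onto C7 with inversion, which gives the α-epoxide. The route is rejoined at 18.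

Step 7. The copper enolate may be protonated or reduced further before it adds to the hindered ketone next to the quaternary carbon, and the aldolate may revert on warming, with loss of the C3 configuration. The fallback sets out from 11 and separates reduction from ring closure. 1,4-Hydrosilylation (Et3SiH, RhCl(PPh3)3 cat., toluene, 50 °C) should give the silyl enol ether (R)-2,5-dimethyl-2-[(Z)-4-(triethylsilyloxy)pent-3-en-1-yl]cyclohept-4-en-1-one F3. MeLi in THF at −78 °C releases the lithium Z-enolate of (R)-2,5-dimethyl-2-(4-oxopentyl)cyclohept-4-en-1-one F4. This closes through the same metal-bridged transition state to the lithium aldolate of 14 F5, which is protonated with aq. NH4Cl at low temperature. The route is rejoined at 14.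

**Further compounds**

F1 | step 12 | (3R,3aS,6R,7R,8aR)-6,8a-dimethyl-3-(propan-2-yl)-3a-(triethylsilyloxy)decahydroazulene-6,7-diol | O[C@@H]1C[C@@]2(C)CC[C@H](C(C)C)[C@@]2(O[Si](CC)(CC)CC)CC[C@@]1(C)O
F2 | step 11 | (3R,3aS,6R,7R,8aR)-7-bromo-6,8a-dimethyl-3-(propan-2-yl)-3a-(triethylsilyloxy)decahydroazulen-6-ol | Br[C@@H]1C[C@@]2(C)CC[C@H](C(C)C)[C@@]2(O[Si](CC)(CC)CC)CC[C@@]1(C)O
F3 | step 7 | (R)-2,5-dimethyl-2-[(Z)-4-(triethylsilyloxy)pent-3-en-1-yl]cyclohept-4-en-1-one | CC1=CC[C@@](C)(CC/C=C(/C)O[Si](CC)(CC)CC)C(=O)CC1
F4 | step 7 | lithium Z-enolate of (R)-2,5-dimethyl-2-(4-oxopentyl)cyclohept-4-en-1-one | CC1=CC[C@@](C)(CC/C=C(/C)O[Li])C(=O)CC1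
F5 | step 7 | lithium aldolate of 14 | CC1=CC[C@@]2(C)CC[C@H](C(C)=O)[C@@]2(O[Li])CC1
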